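**Retrosynthetic overview**
1. The 1,4-dioxane is opened last: hetero-Diels–Alder addition of the ortho-quinone of 6-oxopristimerol (33, rings A–E) across C1=C5 of (7R,10R)-guaia-1(5),3,11-triene 41.
2. The strategy rests on ring B, the C5–C6(=O)–C7=C8–C9(Me)–C10 ring fused to aromatic ring A. It is read as an aryne [4+2] adduct, so C5–C6 and C9–C10 are cut to 4,5-dimethoxy-3-methylbenzyne (from silyl triflate 7) and the C6=C7–C8=C9 ethoxydiene 29.
3. Diene 29 comes from the C8 enol triflate of a C/D/E tricycle built E → D → C: ring E keto ester, asymmetric Michael addition and aldol (ring D), cis hydrogenation, Robinson annulation (ring C), carbonyl shift C9 → C8 with the C9 methyl, methylations at C20 and C14.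
4. Triene 41 comes from (2R,5R)-dihydrocarvone by one-carbon ring expansion, cyclopentenone annulation and methylation of a dienyl triflate.
5. Ring order: E, D, C, then B onto preformed ring A, then the dioxane that carries the hydroazulene.

Key step: step 19

Remark: friedelane locants are used for the triterpene half (ring C: C8, C9, C11–C14; ring D: C13–C18; ring E: C17–C22; ester carbon on C20) and guaiane locants for the sesquiterpene half; α/β refer to the usual steroid-type drawing.
Remark: C20 is carried as an epimer mixture in 9–21, and C8, C9 and C14 are uncontrolled in 21–25; each of these centres is later planar or erased, so the SMILES leave them open.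
Remark: commercial (+)-dihydrocarvone is assumed to be equilibrated (NaOMe) and freed of its cis isomer by chromatography before use as 34; it replaces (R)-limonene as the chiral-pool source of C7.

Step 1
Reactants: 1 2,3-dimethoxytoluene
Product: 2 1-bromo-3,4-dimethoxy-2-methylbenzene
Conditions: NBS, MeCN, 0 °C to rt
Reagents that add atoms: N-bromosuccinimide, O=C1CCC(=O)N1Br
Why: Electrophilic aromatic bromination should go para to the 3-methoxy group, the only donor that can lie in the ring plane, which is the position next to the methyl group.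

Step 2
Reactants: 2 1-bromo-3,4-dimethoxy-2-methylbenzene
Product: 3 3,4-dimethoxy-2-methylphenol
Conditions: KOH, Pd2(dba)3 (cat.), t-BuXPhos (cat.), dioxane/H2O, 100 °C
Reagents that add atoms: potassium hydroxide, [K+].[OH-]
Why: Palladium-catalysed hydroxylation of aryl bromides with hydroxide and a bulky biaryl phosphine tolerates the ortho methyl group and gives the phenol directly (C–O cross-coupling).

Step 3
Reactants: 3 3,4-dimethoxy-2-methylphenol
Product: 4 6-bromo-3,4-dimethoxy-2-methylphenol
Conditions: NBS, CH2Cl2, −30 to 0 °C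
Reagents that add atoms: N-bromosuccinimide, O=C1CCC(=O)N1Br
Why: The free hydroxyl is the strongest director and its para position is blocked, so bromination should enter the only open ortho position (phenol ortho-bromination).

Step 4
Reactants: 4 6-bromo-3,4-dimethoxy-2-methylphenol
Product: 7 3,4-dimethoxy-2-methyl-6-(trimethylsilyl)phenyl trifluoromethanesulfonate, via trimethylsilyl ether 5 (not isolated), via lithium phenolate 6 (not isolated)
Conditions: (Me3Si)2NH, THF, reflux, evaporate; n-BuLi, THF, −78 °C; Tf2O, −78 to 0 °C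
Reagents that add atoms: hexamethyldisilazane, C[Si](C)(C)N[Si](C)(C)C; trifluoromethanesulfonic anhydride, O=S(=O)(OS(=O)(=O)C(F)(F)F)C(F)(F)F
Why: Halogen–lithium exchange on the silyl ether triggers a 1,3 O-to-C silyl shift (retro-Brook rearrangement) and the phenolate is then triflated, the standard route to ortho-silyl aryl triflates.

Step 5
Reactants: 8 methyl 3-hydroxy-4-methylbenzoate
Product: 9 methyl 3-hydroxy-4-methylcyclohexane-1-carboxylate (stereoisomer mixture)
Conditions: H2 (50 bar), 5% Rh/Al2O3, MeOH, 50 °C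
Reagents that add atoms: none
Why: Rhodium on alumina hydrogenates phenols to cyclohexanols without hydrogenolysis and leaves the ester untouched (arene hydrogenation); the new centres need no control.

Step 6
Reactants: 9 methyl 3-hydroxy-4-methylcyclohexane-1-carboxylate
Product: 10 methyl 4-methyl-3-oxocyclohexane-1-carboxylate (racemic, epimer mixture)
Conditions: TEMPO (cat.), KBr (cat.), NaOCl, NaHCO3, CH2Cl2/H2O, 0 °C
Reagents that add atoms: none
Why: Oxoammonium oxidation turns the secondary alcohol into the ketone under buffered conditions that do not touch the ester (TEMPO/hypochlorite oxidation).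

Step 7
Reactants: 10 methyl 4-methyl-3-oxocyclohexane-1-carboxylate; 11 (S)-1-phenylethylamine; 12 pent-1-en-3-one
Product: 15 methyl (4R)-4-methyl-3-oxo-4-(3-oxopentyl)cyclohexane-1-carboxylate, via imine 13 (not isolated), via Michael adduct imine 14 (not isolated)
Conditions: 11, TsOH (cat.), toluene, reflux with water removal; 12, THF, 40 °C; then aq. AcOH, rt
Reagents that add atoms: water, O
Why: The imine reacts through its more substituted secondary enamine tautomer in an aza-ene-like Michael addition, and the phenylethyl group shields one face so that quaternary C17 should form with R configuration whatever the C20 epimer (asymmetric Michael addition of a chiral imine).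

Step 8
Reactants: 15 methyl (4R)-4-methyl-3-oxo-4-(3-oxopentyl)cyclohexane-1-carboxylate
Product: 16 methyl (4aR)-4a,8-dimethyl-7-oxo-1,2,3,4,4a,5,6,7-octahydronaphthalene-2-carboxylate (D/E enone: C14 ketone, C13=C18)
Conditions: NaOMe, MeOH, reflux
Reagents that add atoms: none
Why: Base-mediated intramolecular aldol condensation of the 1,5-diketone closes ring D as the conjugated C13=C18 enone (second half of a Robinson annulation).

Step 9
Reactants: 16 D/E enone
Product: 17 methyl (4aR,8aS)-4a,8-dimethyl-7-oxodecahydronaphthalene-2-carboxylate (cis-fused: 17β-Me, 18β-H)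
Conditions: H2 (4 bar), 10% Pd/C, MeOH, Et3N, rt
Reagents that add atoms: none
Why: Heterogeneous hydrogenation of 10-methyl-octalones in basic medium delivers hydrogen to the face that carries the angular methyl, which should set 18β-H and the cis D/E fusion (enone hydrogenation); C13 stays epimerisable.

Step 10
Reactants: 17 cis-fused D/E ketone; 18 but-3-en-2-one
Product: 20 C/D/E tricyclic 9-oxo-8(14)-ene ester (13α-Me), via Michael adduct diketone 19 (not isolated)
Conditions: 18, NaOMe (cat.), MeOH, 0 °C to rt; then NaOMe, MeOH, reflux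
Reagents that add atoms: none
Why: The thermodynamic enolate of the cis-fused ketone lies toward C13 and should add to the enone on the convex face, syn to H-18 and anti to the ring E carbon on C18, which sets 13α-methyl before aldol condensation closes ring C (Robinson annulation).

Step 11
Reactants: 20 tricyclic 9-oxo-8(14)-ene ester
Product: 21 tricyclic 9-hydroxy-9-methyl-8(14)-ene ester
Conditions: MeLi, CeCl3, THF, −78 °C
Reagents that add atoms: methyllithium, [Li]C
Why: The organocerium reagent adds 1,2 to the hindered enone without enolisation and is too slow toward the ester at low temperature (organocerium carbonyl addition); the C9 configuration is irrelevant.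

Step 12
Reactants: 21 tricyclic 9-hydroxy-9-methyl-8(14)-ene ester
Product: 22 tricyclic 9-hydroxy-9,20β-dimethyl-8(14)-ene 20α-methyl ester
Conditions: LiN(i-Pr)2 (2.3 equiv), THF, −78 to −30 °C; MeI, −78 to 0 °C
Reagents that add atoms: iodomethane, CI
Why: With the alkoxide in place the second equivalent of base forms the ester enolate, and methyl iodide should enter on the convex β face of the cis-fused D/E unit, equatorial on ring E and away from axial C13 with its methyl, which gives 20β-methyl (ester enolate alkylation).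

Step 13
Reactants: 22 tricyclic 9-hydroxy-9,20β-dimethyl-8(14)-ene ester
Product: 23 tricyclic 8,9-dihydroxy-9,20β-dimethyl ester
Conditions: BH3·SMe2, THF, 0 to 45 °C; then NaOH, H2O2, 0 °C to rt
Reagents that add atoms: hydrogen peroxide, OO
Why: Borane places boron at the less substituted C8 of the trisubstituted alkene and oxidation gives the C8 alcohol (hydroboration–oxidation); the C8 and C14 configurations are erased later.

Step 14
Reactants: 23 tricyclic 8,9-diol
Product: 24 tricyclic 9-hydroxy-9,20β-dimethyl-8-oxo ester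
Conditions: (COCl)2, DMSO, CH2Cl2, −78 °C; Et3N, −78 to 0 °C
Reagents that add atoms: none
Why: Activated DMSO oxidises the secondary C8 alcohol while the tertiary C9 alcohol cannot react (Swern oxidation).

Step 15
Reactants: 24 tricyclic 9-hydroxy-8-ketone
Product: 25 tricyclic 9,20β-dimethyl-8-oxo-9(11)-ene ester (14-H)
Conditions: SOCl2, pyridine, CH2Cl2, −20 to 0 °C; then DBU (cat.), toluene, 60 °C
Reagents that add atoms: none
Why: The tertiary chlorosulfite eliminates to the conjugated enone and the amidine base equilibrates any exocyclic or chloride isomer to the endocyclic C9=C11 enone (dehydration of a tertiary α-ketol).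

Step 16
Reactants: 25 tricyclic 8-oxo-9(11)-ene ester
Product: 26 tricyclic 9,14β,20β-trimethyl-8-oxo-9(11)-ene ester (13α-Me)
Conditions: LiN(i-Pr)2 (1.1 equiv), THF, −78 °C; MeI, DMPU, −78 to −20 °C
Reagents that add atoms: iodomethane, CI
Why: Kinetic deprotonation of the enone occurs at the α' carbon C14, and methyl iodide should approach anti to the pseudoaxial 13α-methyl, which gives the trans vicinal 13α,14β-dimethyl pair (α'-alkylation of an enone).

Step 17
Reactants: 26 tricyclic 14β-methyl 8-oxo-9(11)-ene ester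
Product: 27 tricyclic C8 enol triflate (9-methyl-8-ene)
Conditions: LiBH(s-Bu)3 (L-Selectride), THF, −78 °C; PhNTf2, −78 to 0 °C
Reagents that add atoms: N-phenyl-bis(trifluoromethanesulfonimide), O=S(=O)(N(c1ccccc1)S(=O)(=O)C(F)(F)F)C(F)(F)F
Why: The hindered borohydride delivers hydride to the β carbon C11 because the carbonyl is flanked by quaternary C14, and the regiodefined enolate is trapped on oxygen (conjugate reduction–triflation).

Step 18
Reactants: 27 tricyclic C8 enol triflate; 28 (E)-2-(2-ethoxyvinyl)-4,4,5,5-tetramethyl-1,3,2-dioxaborolane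
Product: 29 tricyclic 8-[(E)-2-ethoxyvinyl]-9-methyl-8-ene ester (C6=C7–C8=C9 diene)
Conditions: Pd(dppf)Cl2 (cat.), K3PO4, dioxane/H2O, 70 °C
Reagents that add atoms: none
Why: Suzuki–Miyaura coupling of the enol triflate with the (E)-alkenyl boronate proceeds with retention of alkene geometry and gives the 1-ethoxydiene.

Step 19
Reactants: 29 tricyclic ethoxydiene; 7 3,4-dimethoxy-2-methyl-6-(trimethylsilyl)phenyl trifluoromethanesulfonate
Product: 31 pentacyclic 6α-ethoxy-7-ene dimethyl ether, via aryne 30 (not isolated)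
Conditions: 7 (slow addition), CsF, MeCN/toluene, 25 to 45 °C
Reagents that add atoms: none
Why: Fluoride attacks silicon and the aryl anion expels triflate to give 4,5-dimethoxy-3-methylbenzyne 30, which adds in a concerted, asynchronous [4+2] reaction to the s-cis C6=C7–C8=C9 diene. The closest known reaction type is the aryne Diels–Alder reaction of 1-alkoxy-1,3-dienes that gives 1-alkoxy-1,4-dihydronaphthalenes. Ring B is closed by this intermolecular [4+2] annulation, which forms C5–C6 and C9–C10 together and leaves the C7=C8 alkene in place. C9 is set by approach of the aryne to the α face, anti to the pseudoaxial 14β-methyl that covers the other face of the diene, and C6 follows from suprafacial addition to the (E)-enol ether (6α-OEt, erased in step 20). The step needs C9 to bond to C10, which the C4 methyl should secure by steering the fully substituted, nucleophilic C9 terminus to the unflanked aryne carbon while the small CH(OEt) terminus bonds next to the methyl. It also needs [4+2] to outrun ene and [2+2] pathways, which is helped by A(1,3) strain with quaternary C14 that holds the ethoxyvinyl group s-cis and by slow release of the aryne.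

Step 20
Reactants: 31 pentacyclic 6α-ethoxy-7-ene dimethyl ether
Product: 32 6-oxopristimerol dimethyl ether (6-oxo-7-ene)
Conditions: DDQ, CH2Cl2/H2O, 0 °C to rt
Reagents that add atoms: water, O
Why: DDQ abstracts the hydride at C6, which is benzylic to the electron-rich ring, allylic and α to oxygen, and water collapses the oxocarbenium ion to the enone with loss of ethanol (oxidative cleavage of a benzylic ether).

Step 21
Reactants: 32 6-oxopristimerol dimethyl ether
Product: 33 6-oxopristimerol (2,3-catechol)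
Conditions: BBr3, CH2Cl2, −78 to −10 °C; MeOH quench
Reagents that add atoms: none
Why: BBr3 cleaves the two aryl methyl ethers at low temperature, where the hindered tertiary methyl ester should react much more slowly (Lewis acid ether cleavage).

Step 22
Reactants: 34 (2R,5R)-dihydrocarvone
Product: 35 ethyl (3R,6R)-3-methyl-2-oxo-6-(prop-1-en-2-yl)cycloheptane-1-carboxylate
Conditions: ethyl diazoacetate, BF3·OEt2, Et2O, 0 °C to rt
Reagents that add atoms: ethyl diazoacetate, CCOC(=O)C=[N+]=[N-]
Why: BF3-promoted addition of the diazo ester to the ketone is followed by migration of the less substituted α-methylene with loss of nitrogen, so the ring grows by one carbon between guaiane C1 and C6 and neither stereocentre is touched (Tiffeneau–Demjanov-type ring expansion).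

Step 23
Reactants: 35 seven-ring β-keto ester
Product: 36 ethyl (3R,6R)-3-methyl-6-(prop-1-en-2-yl)-2-(trifluoromethylsulfonyloxy)cyclohept-1-ene-1-carboxylate
Conditions: NaH, Et2O, 0 °C; Tf2O, −78 to 0 °C
Reagents that add atoms: trifluoromethanesulfonic anhydride, O=S(=O)(OS(=O)(=O)C(F)(F)F)C(F)(F)F
Why: The β-keto ester enolate is triflated on oxygen, which fixes the C1=C5 double bond and ends any epimerisation at C10 (enol triflate formation).

Step 24
Reactants: 36 seven-ring enol triflate
Product: 37 ethyl (3R,6R)-2-(3-ethoxy-3-oxopropyl)-3-methyl-6-(prop-1-en-2-yl)cyclohept-1-ene-1-carboxylate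
Conditions: IZnCH2CH2CO2Et (from ethyl 3-iodopropanoate, Zn dust, THF), Pd(PPh3)4 (cat.), THF/DMA, 50 °C
Reagents that add atoms: (3-ethoxy-3-oxopropyl)zinc iodide, CCOC(=O)CC[Zn]I, made in the flask from ethyl 3-iodopropanoate, CCOC(=O)CCI
Why: Palladium-catalysed coupling of the zinc homoenolate with the β-triflyloxy enoate attaches C2 and C3 at C1 (Negishi coupling).

Step 25
Reactants: 37 seven-ring diester
Product: 39 (4R,7R)-4-methyl-7-(prop-1-en-2-yl)-3,4,5,6,7,8-hexahydroazulen-1(2H)-one, via bicyclic keto ester 38 (not isolated)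
Conditions: KOt-Bu, THF, 0 °C to rt; AcOH; then LiCl, DMSO, H2O, 150 °C
Reagents that add atoms: none
Why: The chain ester enolate attacks the ring ester to close the five-membered ring (Dieckmann condensation), and chloride-induced dealkylation with loss of CO2 then removes the extra ester (Krapcho decarboxylation).

Step 26
Reactants: 39 bicyclic enone
Product: 40 (4R,7R)-4-methyl-7-(prop-1-en-2-yl)-3,4,5,6,7,8-hexahydroazulen-1-yl trifluoromethanesulfonate
Conditions: LiN(i-Pr)2, THF, −78 °C; PhNTf2, −78 to 0 °C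
Reagents that add atoms: N-phenyl-bis(trifluoromethanesulfonimide), O=S(=O)(N(c1ccccc1)S(=O)(=O)C(F)(F)F)C(F)(F)F
Why: Kinetic deprotonation at the α' methylene C3 and O-triflation give the cross-conjugated dienyl triflate, which places the diene exactly at C3=C4 and C1=C5 (enol triflate formation).

Step 27
Reactants: 40 dienyl triflate
Product: 41 (4R,7R)-1,4-dimethyl-7-(prop-1-en-2-yl)-3,4,5,6,7,8-hexahydroazulene, that is (7R,10R)-guaia-1(5),3,11-triene
Conditions: MeMgBr, Fe(acac)3 (cat.), THF/NMP, −30 °C; used at once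
Reagents that add atoms: methylmagnesium bromide, C[Mg]Br
Why: Iron-catalysed coupling of alkenyl triflates with methylmagnesium bromide is fast at low temperature, so the methyl group is installed before the cyclopentadiene can undergo 1,5-hydrogen shifts (Kumada-type cross-coupling).

Step 28
Reactants: 33 6-oxopristimerol; 41 (7R,10R)-guaia-1(5),3,11-triene
Product: 43 target CNP0317749.1, via ortho-quinone 42 (not isolated)
Conditions: Ag2O, Na2SO4, CH2Cl2, 0 °C, filter; then 41, CH2Cl2, −20 °C to rt, dark
Reagents that add atoms: none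
Why: The ortho-quinone acts as an electron-poor heterodiene toward the electron-rich C1=C5 bond of the cyclopentadiene (inverse-demand hetero-Diels–Alder); the diene terminus C1 should bond to O-3, which leaves the developing phenolate on O-2 conjugated with the C6 ketone, and the quinone should approach anti to the pseudoaxial C10 methyl, which sets both new C–O centres.

**Compound list**
1 | 2,3-dimethoxytoluene | COc1cccc(C)c1OC | starting material
2 | 1-bromo-3,4-dimethoxy-2-methylbenzene | COc1ccc(Br)c(C)c1OC | intermediate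
3 | 3,4-dimethoxy-2-methylphenol | COc1ccc(O)c(C)c1OC | intermediate
4 | 6-bromo-3,4-dimethoxy-2-methylphenol | COc1cc(Br)c(O)c(C)c1OC | intermediate
5 | (6-bromo-3,4-dimethoxy-2-methylphenoxy)trimethylsilane | COc1cc(Br)c(O[Si](C)(C)C)c(C)c1OC | intermediate
6 | lithium 3,4-dimethoxy-2-methyl-6-(trimethylsilyl)phenolate | COc1cc([Si](C)(C)C)c([O-])c(C)c1OC.[Li+] | intermediate
7 | 3,4-dimethoxy-2-methyl-6-(trimethylsilyl)phenyl trifluoromethanesulfonate | COc1cc([Si](C)(C)C)c(OS(=O)(=O)C(F)(F)F)c(C)c1OC | intermediate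
8 | methyl 3-hydroxy-4-methylbenzoate | COC(=O)c1ccc(C)c(O)c1 | starting material
9 | methyl 3-hydroxy-4-methylcyclohexane-1-carboxylate (stereoisomer mixture) | COC(=O)C1CCC(C)C(O)C1 | intermediate
10 | methyl 4-methyl-3-oxocyclohexane-1-carboxylate (racemic, epimer mixture) | COC(=O)C1CCC(C)C(=O)C1 | intermediate
11 | (S)-1-phenylethylamine | C[C@H](N)c1ccccc1 | starting material
12 | pent-1-en-3-one | CCC(=O)C=C | starting material
13 | methyl 4-methyl-3-{[(1S)-1-phenylethyl]imino}cyclohexane-1-carboxylate | C[C@H](N=C1CC(C(=O)OC)CCC1C)c1ccccc1 | intermediate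
14 | methyl (4R)-4-methyl-4-(3-oxopentyl)-3-{[(1S)-1-phenylethyl]imino}cyclohexane-1-carboxylate | C[C@H](N=C1CC(C(=O)OC)CC[C@]1(C)CCC(=O)CC)c1ccccc1 | intermediate
15 | methyl (4R)-4-methyl-3-oxo-4-(3-oxopentyl)cyclohexane-1-carboxylate (C1 epimers) | CCC(=O)CC[C@@]1(C)CCC(C(=O)OC)CC1=O | intermediate
16 | methyl (4aR)-4a,8-dimethyl-7-oxo-1,2,3,4,4a,5,6,7-octahydronaphthalene-2-carboxylate (D/E enone, C20 epimers) | O=C1CC[C@@]2(C)CCC(C(=O)OC)CC2=C1C | intermediate
17 | methyl (4aR,8aS)-4a,8-dimethyl-7-oxodecahydronaphthalene-2-carboxylate (cis-fused, 17β-Me, 18β-H; C13 and C20 epimers) | O=C1CC[C@@]2(C)CCC(C(=O)OC)C[C@H]2C1C | intermediate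
18 | but-3-en-2-one | CC(=O)C=C | starting material
19 | D/E ketone with 13α-methyl and 13β-(3-oxobutyl) | O=C1CC[C@@]2(C)CCC(C(=O)OC)C[C@H]2[C@]1(C)CCC(C)=O | intermediate
20 | C/D/E tricycle: 9-oxo-8(14)-ene, 13α-Me, 17β-Me, 18β-H, 20-CO2Me (C20 epimers) | O=C1C=C2CC[C@@]3(C)CCC(C(=O)OC)C[C@H]3[C@]2(C)CC1 | intermediate
21 | C/D/E tricycle: 9-hydroxy-9-methyl-8(14)-ene, 20-CO2Me (C9 and C20 epimers) | CC1(O)C=C2CC[C@@]3(C)CCC(C(=O)OC)C[C@H]3[C@]2(C)CC1 | intermediate
22 | C/D/E tricycle: 9-hydroxy-9-methyl-8(14)-ene, 20β-Me, 20α-CO2Me | CC1(O)C=C2CC[C@@]3(C)CC[C@@](C)(C(=O)OC)C[C@H]3[C@]2(C)CC1 | intermediate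
23 | C/D/E tricycle: 8,9-dihydroxy-9-methyl, 20β-Me, 20α-CO2Me (C8, C9, C14 uncontrolled) | CC1(O)C(O)C2CC[C@@]3(C)CC[C@@](C)(C(=O)OC)C[C@H]3[C@]2(C)CC1 | intermediate
24 | C/D/E tricycle: 9-hydroxy-9-methyl-8-oxo, 20β-Me, 20α-CO2Me | CC1(O)C(=O)C2CC[C@@]3(C)CC[C@@](C)(C(=O)OC)C[C@H]3[C@]2(C)CC1 | intermediate
25 | C/D/E tricycle: 9-methyl-8-oxo-9(11)-ene, 14-H, 20β-Me, 20α-CO2Me | CC1=CC[C@@]2(C)[C@@H]3C[C@](C)(C(=O)OC)CC[C@]3(C)CCC2C1=O | intermediate
26 | C/D/E tricycle: 9-methyl-8-oxo-9(11)-ene, 13α-Me, 14β-Me, 20β-Me, 20α-CO2Me | CC1=CC[C@@]2(C)[C@@H]3C[C@](C)(C(=O)OC)CC[C@]3(C)CC[C@]2(C)C1=O | intermediate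
27 | C/D/E tricycle: C8 enol triflate, 9-methyl-8-ene | FC(F)(F)S(=O)(=O)OC1=C(C)CC[C@@]2(C)[C@@H]3C[C@](C)(C(=O)OC)CC[C@]3(C)CC[C@]12C | intermediate
28 | (E)-2-(2-ethoxyvinyl)-4,4,5,5-tetramethyl-1,3,2-dioxaborolane | CCO/C=C/B1OC(C)(C)C(C)(C)O1 | starting material
29 | C/D/E tricycle: 8-[(E)-2-ethoxyvinyl]-9-methyl-8-ene methyl ester | CCO/C=C/C1=C(C)CC[C@@]2(C)[C@@H]3C[C@](C)(C(=O)OC)CC[C@]3(C)CC[C@]12C | intermediate
30 | 4,5-dimethoxy-3-methylbenzyne | COC1=CC#CC(C)=C1OC | intermediate
31 | pentacyclic 6α-ethoxy-7-ene 2,3-dimethyl ether (9β-Me) | COc1cc2c(c(C)c1OC)[C@@H](OCC)C=C1[C@@]2(C)CC[C@@]2(C)[C@@H]3C[C@](C)(C(=O)OC)CC[C@]3(C)CC[C@]12C | intermediate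
32 | 6-oxopristimerol dimethyl ether | COc1cc2c(c(C)c1OC)C(=O)C=C1[C@@]2(C)CC[C@@]2(C)[C@@H]3C[C@](C)(C(=O)OC)CC[C@]3(C)CC[C@]12C | intermediate
33 | 6-oxopristimerol | Cc1c(O)c(O)cc2c1C(=O)C=C1[C@@]2(C)CC[C@@]2(C)[C@@H]3C[C@](C)(C(=O)OC)CC[C@]3(C)CC[C@]12C | intermediate
34 | (2R,5R)-2-methyl-5-(prop-1-en-2-yl)cyclohexan-1-one (trans-dihydrocarvone) | C=C(C)[C@@H]1CC[C@@H](C)C(=O)C1 | starting material
35 | ethyl (3R,6R)-3-methyl-2-oxo-6-(prop-1-en-2-yl)cycloheptane-1-carboxylate (C1 epimers) | C=C(C)[C@@H]1CC[C@@H](C)C(=O)C(C(=O)OCC)C1 | intermediate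
36 | ethyl (3R,6R)-3-methyl-6-(prop-1-en-2-yl)-2-(trifluoromethylsulfonyloxy)cyclohept-1-ene-1-carboxylate | C=C(C)[C@@H]1CC[C@@H](C)C(OS(=O)(=O)C(F)(F)F)=C(C(=O)OCC)C1 | intermediate
37 | ethyl (3R,6R)-2-(3-ethoxy-3-oxopropyl)-3-methyl-6-(prop-1-en-2-yl)cyclohept-1-ene-1-carboxylate | C=C(C)[C@@H]1CC[C@@H](C)C(CCC(=O)OCC)=C(C(=O)OCC)C1 | intermediate
38 | ethyl (4R,7R)-4-methyl-1-oxo-7-(prop-1-en-2-yl)-1,2,3,4,5,6,7,8-octahydroazulene-2-carboxylate | C=C(C)[C@@H]1CC[C@@H](C)C2=C(C1)C(=O)C(C(=O)OCC)C2 | intermediate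
39 | (4R,7R)-4-methyl-7-(prop-1-en-2-yl)-3,4,5,6,7,8-hexahydroazulen-1(2H)-one | C=C(C)[C@@H]1CC[C@@H](C)C2=C(C1)C(=O)CC2 | intermediate
40 | (4R,7R)-4-methyl-7-(prop-1-en-2-yl)-3,4,5,6,7,8-hexahydroazulen-1-yl trifluoromethanesulfonate | C=C(C)[C@@H]1CC[C@@H](C)C2=C(C1)C(OS(=O)(=O)C(F)(F)F)=CC2 | intermediate
41 | (7R,10R)-guaia-1(5),3,11-triene | C=C(C)[C@@H]1CC[C@@H](C)C2=C(C1)C(C)=CC2 | intermediate
42 | ortho-quinone of 6-oxopristimerol (2,3,6-trioxo-1(10),4,7-triene) | O=C1C(=O)C(C)=C2C(=O)C=C3[C@@](C)(CC[C@@]4(C)[C@@H]5C[C@](C)(C(=O)OC)CC[C@]5(C)CC[C@]34C)C2=C1 | intermediate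
43 | CNP0317749.1 | C=C(C)[C@@H]1CC[C@@H](C)[C@@]23CC=C(C)[C@]2(C1)Oc1cc2c(c(C)c1O3)C(=O)C=C1[C@@]2(C)CC[C@@]2(C)[C@@H]3C[C@](C)(C(=O)OC)CC[C@]3(C)CC[C@]12C | target

**Totals**
Total step count: 28
Longest linear sequence: 18 steps (8 to 43 through steps 5–21 and 28)

**Steps most likely to fail**

Step 19. The aryne may be consumed by an ene reaction at the C9 methyl or C11 hydrogens, by [2+2] addition to the enol ether, or by addition in the reverse orientation. Fallback: ring B is closed by a cationic arylation instead. It sets out from 2 and 27. Suzuki–Miyaura vinylation of 2 (vinylboronic acid pinacol ester, Pd(dppf)Cl2, K2CO3) gives 1-ethenyl-3,4-dimethoxy-2-methylbenzene F1. Hydroboration with 9-BBN gives 9-[2-(3,4-dimethoxy-2-methylphenyl)ethyl]-9-borabicyclo[3.3.1]nonane F2, and B-alkyl Suzuki coupling with 27 gives the aryl-ethyl tetrasubstituted alkene F3. MeSO3H in CH2Cl2 protonates C8, and the tertiary C9 cation is captured on the α face by C10 of the arene, para to the 3-methoxy group, to give the 6,7,8-saturated pentacycle F4. DDQ in wet dioxane oxidises the benzylic C6 methylene to the 7,8-dihydro ketone F5, and IBX in DMSO introduces the C7=C8 bond. The sequence comes back to the route at 32.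

Step 28. The cyclopentadiene may isomerise by 1,5-hydrogen shifts or dimerise before it is trapped, and the quinone may add as a carbon diene or in the other orientation. Fallback: the two C–O bonds are made one after the other. It sets out from 41 and 33. mCPBA (NaHCO3, CH2Cl2, −40 °C) epoxidises the tetrasubstituted C1=C5 bond anti to the C10 methyl to give the vinyl epoxide F6. Pd(PPh3)4 opens it to a π-allyl alkoxide, and the more acidic 2-hydroxyl of 33 (para to the carbon that bears the C6 ketone) adds at the proximal terminus C5 with net retention to give the hydroxy aryl ether F7. A trace of TsOH then ionises the tertiary C1 alcohol and the 3-hydroxyl closes the cis-fused dioxane. The sequence comes back at 43.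

Step 16. Deprotonation may occur at γ-C12 or at the C9 methyl instead of the hindered C14, and methyl iodide may not discriminate the two faces next to quaternary C13. Fallback: the methyl group is delivered as a cyclopropane methylene. It sets out from 25. LiN(i-Pr)2 and Me3SiCl give the cross-conjugated silyl dienol ether F8. Et2Zn/CH2I2 cyclopropanates the electron-rich C8=C14 bond on the β face (Simmons–Smith reaction) to give the siloxycyclopropane F9, and NaOH in MeOH opens the ring toward the less substituted carbon to give the 14β-methyl ketone. The sequence comes back at 26.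

Further compounds
F1 | step 19 | 1-ethenyl-3,4-dimethoxy-2-methylbenzene | C=Cc1ccc(OC)c(OC)c1C
F2 | step 19 | 9-[2-(3,4-dimethoxy-2-methylphenyl)ethyl]-9-borabicyclo[3.3.1]nonane | COc1ccc(CCB2C3CCCC2CCC3)c(C)c1OC
F3 | step 19 | C/D/E tricycle with 8-[2-(3,4-dimethoxy-2-methylphenyl)ethyl]-9-methyl-8-ene | COc1ccc(CCC2=C(C)CC[C@@]3(C)[C@@H]4C[C@](C)(C(=O)OC)CC[C@]4(C)CC[C@]23C)c(C)c1OC
F4 | step 19 | 6-deoxo-7,8-dihydro analogue of 32 (C8 open) | COc1cc2c(c(C)c1OC)CCC1[C@@]2(C)CC[C@@]2(C)[C@@H]3C[C@](C)(C(=O)OC)CC[C@]3(C)CC[C@]12C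
F5 | step 19 | 7,8-dihydro analogue of 32 (C8 open) | COc1cc2c(c(C)c1OC)C(=O)CC1[C@@]2(C)CC[C@@]2(C)[C@@H]3C[C@](C)(C(=O)OC)CC[C@]3(C)CC[C@]12C
F6 | step 28 | 1β,5β-epoxide of 41 | C=C(C)[C@@H]1CC[C@@H](C)[C@@]23CC=C(C)[C@]2(C1)O3
F7 | step 28 | 5β-aryl ether (through O-2 of 33) with 1β-hydroxyl | C=C(C)[C@@H]1CC[C@@H](C)[C@@]2(O)CC=C(C)[C@]2(C1)Oc1cc2c(c(C)c1O)C(=O)C=C1[C@@]2(C)CC[C@@]2(C)[C@@H]3C[C@](C)(C(=O)OC)CC[C@]3(C)CC[C@]12C
F8 | step 16 | 8-trimethylsilyloxy-8(14),9(11)-diene from 25 | CC1=CC[C@@]2(C)[C@@H]3C[C@](C)(C(=O)OC)CC[C@]3(C)CCC2=C1O[Si](C)(C)C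
F9 | step 16 | 8α-trimethylsilyloxy-8β,14β-methano-9(11)-ene | CC1=CC[C@@]2(C)[C@@H]3C[C@](C)(C(=O)OC)CC[C@]3(C)CC[C@@]24C[C@@]14O[Si](C)(C)C
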